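## Retrosynthetic overview

- The target is traced back to a (3S)-isoflavan whose ring B is a free 2',5'-hydroquinone; oxidation of ring B to the quinone is the last event.
- That isoflavan comes from a cis-pterocarpan by hydrogenolysis of the benzylic C4–O2' bond and of two benzyl ethers, so the furan ring is a temporary ring.
- The pterocarpan comes from a symmetric (E)-stilbene bis(methoxymethyl ether) in one acid-catalyzed cascade: the pyran ring closes first by the bond between C2 (the CH2 of a methoxymethyl group on O1) and C3, then the furan ring closes by C4–O2'.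
- Enabling feature: ring A (the benzo ring of the chroman) and quinone ring B are the same 2,3-dimethoxy-1,4-dioxygenated benzene unit, and each carries an oxygen ortho to its link to the C3–C4 unit (O1 on C8a, the carbonyl oxygen on C2'). The C3=C4 stilbene is therefore a dimer of one aldehyde, O1 can deliver C2 to C3, and O2' can hold C4.
- The stilbene comes from McMurry dimerization of one aldehyde made from 2,3,4-trimethoxybenzaldehyde. Ring order: both benzene rings are bought, pyran then furan form in the key step, and the furan is opened and the quinone formed at the end.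

Key step: step 6

Remark: chroman numbering is used (O1, C2, C3, C4; ring A is the benzo ring, ring B the quinone joined through C1'); the stereocenter C3 is read as (S), and the enantiomer of the acid catalyst in step 6 is to be assigned by experiment so that the (6aS,11aS) product results.

## Route

Step 1
Reactants: 1 2,3,4-trimethoxybenzaldehyde
Product: 2 2-hydroxy-3,4-dimethoxybenzaldehyde
Conditions: BCl3 (1.1 equiv), CH2Cl2, 0 °C to rt; then H2O
Reagents that add atoms: none
Why: Chelation-controlled Lewis acid O-demethylation, in which BCl3 bridges the formyl oxygen and the neighbouring 2-methoxy oxygen so that only the methyl ether ortho to the aldehyde should be cleaved.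

Step 2
Reactants: 2 2-hydroxy-3,4-dimethoxybenzaldehyde
Product: 4 2,5-dihydroxy-3,4-dimethoxybenzaldehyde, via potassium 5-formyl-4-hydroxy-2,3-dimethoxyphenyl sulfate 3 (not isolated)
Conditions: K2S2O8, aq KOH, 0 °C to rt; then HCl, 80 °C
Reagents that add atoms: potassium peroxodisulfate K2S2O8, [K+].[K+].[O-]S(=O)(=O)OOS(=O)(=O)[O-]
Why: Elbs persulfate oxidation, in which the phenoxide attacks the peroxide oxygen through its para carbon (the only free ortho or para position of 2) and the aryl sulfate is then hydrolysed by acid to the hydroquinone.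

Step 3
Reactants: 4 2,5-dihydroxy-3,4-dimethoxybenzaldehyde
Product: 5 5-(benzyloxy)-2-hydroxy-3,4-dimethoxybenzaldehyde
Conditions: BnBr (1.05 equiv), K2CO3 (1.1 equiv), acetone, reflux
Reagents that add atoms: benzyl bromide, BrCc1ccccc1
Why: Williamson etherification that should be selective for the 5-hydroxyl because the 2-hydroxyl is hydrogen-bonded to the formyl group and its phenoxide is the weaker nucleophile, as in the selective 5-O-alkylation of 2,5-dihydroxyaryl carbonyl compounds.

Step 4
Reactants: 5 5-(benzyloxy)-2-hydroxy-3,4-dimethoxybenzaldehyde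
Product: 6 5-(benzyloxy)-3,4-dimethoxy-2-(methoxymethoxy)benzaldehyde
Conditions: MOMCl, iPr2NEt, CH2Cl2, 0 °C to reflux
Reagents that add atoms: chloromethyl methyl ether, COCCl
Why: O-alkylation of the phenol with an alpha-chloro ether gives the mixed formaldehyde acetal, which protects the phenol through the olefination and carries the carbon that later becomes C2.

Step 5
Reactants: 6 5-(benzyloxy)-3,4-dimethoxy-2-(methoxymethoxy)benzaldehyde (two molecules)
Product: 7 (E)-1,2-bis[5-(benzyloxy)-3,4-dimethoxy-2-(methoxymethoxy)phenyl]ethene
Conditions: TiCl4, Zn, pyridine, THF, reflux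
Reagents that add atoms: none
Why: McMurry reductive coupling of an aryl aldehyde by low-valent titanium should give the symmetric stilbene with the E isomer favoured, while pyridine tempers the Lewis acidity so that the acetal and benzyl ethers survive.

Step 6
Reactants: 7 (E)-1,2-bis[5-(benzyloxy)-3,4-dimethoxy-2-(methoxymethoxy)phenyl]ethene
Product: 8 (6aS,11aS)-2,8-bis(benzyloxy)-3,4,9,10-tetramethoxy-6a,11a-dihydro-6H-[1]benzofuro[3,2-c]chromene (cis-pterocarpan)
Conditions: chiral confined imidodiphosphorimidate Brønsted acid (IDPi: two 3,3'-diaryl-1,1'-bi-2-naphthol phosphoryl units bridged by nitrogen, each phosphorus bearing an N-trifluoromethylsulfonyl imide group; 5 mol %), CHCl3, −40 °C; Et3N quench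
Reagents that add atoms: none
Why: Proposed new method: the chiral acid ionizes one methoxymethyl acetal of 7 with loss of methanol to an aryloxymethyl oxocarbenium ion held as an ion pair by the confined anion, this carbon adds to the alkene carbon remote from its own ring (Prins cyclization) and so forms the CH2–CH bond and the pyran ring, and the benzylic cation left at the other alkene carbon, stabilized by the para-methoxy group and the ortho ether oxygen of that ring, is captured by the methoxymethyl ether oxygen of the second ring, whose methoxymethyl cation ends with the released methanol as dimethoxymethane and returns the proton. The closest known reaction types are the acid-promoted Prins cyclization of homoallylic methoxymethyl ethers, the asymmetric Prins reaction of aryl olefins with formaldehyde under confined chiral Brønsted acids, and cation capture by an ether oxygen with loss of its alkyl group. The pyran ring closes 6-endo-trig with respect to both the oxocarbenium and the alkene, and the furan ring closes 5-exo-trig at the delocalized benzylic cation. The stereocenter at C6a, the later C3 of the chroman, is set in the carbon–carbon bond formation by the chiral counteranion, which selects the alkene face, and C11a is then set by the substrate because only the cis-fused 6,5-junction is free of strain. The step needs attack at the remote and not the near alkene carbon, which is secured because the alternative is a 5-endo-trig closure at the oxocarbenium, and it needs a single constitution from two acetal groups, which is secured because the two aryl rings are identical and either acetal starts the same cascade.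

Step 7
Reactants: 8 (6aS,11aS)-2,8-bis(benzyloxy)-3,4,9,10-tetramethoxy-6a,11a-dihydro-6H-[1]benzofuro[3,2-c]chromene
Product: 10 5-[(3S)-6-hydroxy-7,8-dimethoxychroman-3-yl]-2,3-dimethoxy-1,4-benzoquinone (CNP0302517.1), via (3S)-3-(2,5-dihydroxy-3,4-dimethoxyphenyl)-7,8-dimethoxychroman-6-ol 9 (not isolated)
Conditions: H2 (1 atm), Pd/C, EtOAc–AcOH, rt; filter under Ar, evaporate; then Ag2O, Na2SO4, Et2O, rt
Reagents that add atoms: none
Why: Catalytic hydrogenolysis should cleave both O-benzyl ethers and the benzylic C11a–O bond (the known opening of pterocarpans to 2'-hydroxyisoflavans, which leaves C6a untouched), and neutral Ag2O should then oxidize only the free para-hydroquinone ring to the quinone, because the ring A phenol is a hydroquinone monoether that cannot become a quinone without losing its alkyl group.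

## Compound list

1 | 2,3,4-trimethoxybenzaldehyde | COc1ccc(C=O)c(OC)c1OC | starting material
2 | 2-hydroxy-3,4-dimethoxybenzaldehyde | COc1ccc(C=O)c(O)c1OC | intermediate
3 | potassium 5-formyl-4-hydroxy-2,3-dimethoxyphenyl sulfate | COc1c(OC)c(OS(=O)(=O)[O-])cc(C=O)c1O.[K+] | intermediate
4 | 2,5-dihydroxy-3,4-dimethoxybenzaldehyde | COc1c(OC)c(O)cc(C=O)c1O | intermediate
5 | 5-(benzyloxy)-2-hydroxy-3,4-dimethoxybenzaldehyde | COc1c(OC)c(OCc2ccccc2)cc(C=O)c1O | intermediate
6 | 5-(benzyloxy)-3,4-dimethoxy-2-(methoxymethoxy)benzaldehyde | COCOc1c(C=O)cc(OCc2ccccc2)c(OC)c1OC | intermediate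
7 | (E)-1,2-bis[5-(benzyloxy)-3,4-dimethoxy-2-(methoxymethoxy)phenyl]ethene | COCOc1c(/C=C/c2cc(OCc3ccccc3)c(OC)c(OC)c2OCOC)cc(OCc2ccccc2)c(OC)c1OC | intermediate
8 | (6aS,11aS)-2,8-bis(benzyloxy)-3,4,9,10-tetramethoxy-6a,11a-dihydro-6H-[1]benzofuro[3,2-c]chromene | COc1c(OC)c(OCc2ccccc2)cc2c1O[C@@H]1c3cc(OCc4ccccc4)c(OC)c(OC)c3OC[C@H]21 | intermediate
9 | (3S)-3-(2,5-dihydroxy-3,4-dimethoxyphenyl)-7,8-dimethoxy-3,4-dihydro-2H-chromen-6-ol | COc1c(OC)c(O)c([C@H]2COc3c(cc(O)c(OC)c3OC)C2)cc1O | intermediate
10 | 5-[(3S)-6-hydroxy-7,8-dimethoxy-3,4-dihydro-2H-chromen-3-yl]-2,3-dimethoxycyclohexa-2,5-diene-1,4-dione | COC1=C(OC)C(=O)C([C@H]2COc3c(cc(O)c(OC)c3OC)C2)=CC1=O | target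

## Summary and risks

Total step count: 7. Longest linear sequence: 7 steps (1 to 10; step 5 joins two molecules of the same intermediate).

Steps most likely to fail:

**Step 6.** The small aryloxymethyl cation may not be held tightly enough by the chiral anion for useful face discrimination. The protonated acetal may also lose the phenol instead of methanol, after which proton-initiated closure of the freed phenol onto the stilbene without uptake of the one-carbon unit would divert material. Reversible reopening of the furan ring with proton loss from C6a would erode the configuration.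

The fallback uses known chemistry, sets out from 7 and comes back at 8. Hydroboration–oxidation of the symmetric alkene (BH3·THF; NaOH, H2O2) should give racemic 1,2-bis[5-(benzyloxy)-3,4-dimethoxy-2-(methoxymethoxy)phenyl]ethan-1-ol F1. Dess–Martin oxidation should give the deoxybenzoin 1,2-bis[5-(benzyloxy)-3,4-dimethoxy-2-(methoxymethoxy)phenyl]ethan-1-one F2. Condensation with N,N-dimethylformamide dimethyl acetal (toluene, 90 °C) should give the enaminone 1,2-bis[5-(benzyloxy)-3,4-dimethoxy-2-(methoxymethoxy)phenyl]-3-(dimethylamino)prop-2-en-1-one F3. HCl in MeOH should remove both acetals and close the pyranone at O1–C2 (6-endo addition–elimination, the 5-endo alternative of the other phenol being disfavoured) to 6-(benzyloxy)-3-[5-(benzyloxy)-2-hydroxy-3,4-dimethoxyphenyl]-7,8-dimethoxy-4H-chromen-4-one F4. Noyori–Ikariya asymmetric transfer hydrogenation with dynamic kinetic resolution (RuCl(p-cymene)(TsDPEN) of the configuration that gives the 3S series, HCO2H–Et3N) should reduce the enone double bond and then the configurationally labile isoflavanone to (3S,4S)-6-(benzyloxy)-3-[5-(benzyloxy)-2-hydroxy-3,4-dimethoxyphenyl]-7,8-dimethoxychroman-4-ol F5. Brief acid treatment should ionize the benzylic alcohol so that the 2'-phenol closes the furan to 8.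

**Step 5.** The acetal may be cleaved by Lewis-acidic titanium and zinc chlorides, the coupling may stop at the pinacol stage, or some Z-olefin may form. The fallback sets out from 6 and comes back at 7. Wittig methylenation (Ph3PCH3Br, KOtBu, THF) should give 1-(benzyloxy)-5-ethenyl-2,3-dimethoxy-4-(methoxymethoxy)benzene F6. Homodimerizing olefin metathesis with the second-generation Hoveyda–Grubbs catalyst (CH2Cl2, 40 °C, ethene purged) should then give the E-stilbene 7 under thermodynamic control.

**Step 2.** Conversion in the persulfate hydroxylation of the formyl-deactivated phenol may be low, and the electron-rich hydroquinone may be over-oxidized. The fallback sets out from 2 and comes back at 4. Teuber oxidation with Fremy's salt ON(SO3K)2 (KH2PO4 buffer, H2O–acetone) should give the para-quinone 4,5-dimethoxy-3,6-dioxocyclohexa-1,4-diene-1-carbaldehyde F7, which is reduced at once with aqueous Na2S2O4 to hydroquinone 4.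

## Further compounds

F1 | step 6 | 1,2-bis[5-(benzyloxy)-3,4-dimethoxy-2-(methoxymethoxy)phenyl]ethan-1-ol (racemic) | COCOc1c(CC(O)c2cc(OCc3ccccc3)c(OC)c(OC)c2OCOC)cc(OCc2ccccc2)c(OC)c1OC
F2 | step 6 | 1,2-bis[5-(benzyloxy)-3,4-dimethoxy-2-(methoxymethoxy)phenyl]ethan-1-one | COCOc1c(CC(=O)c2cc(OCc3ccccc3)c(OC)c(OC)c2OCOC)cc(OCc2ccccc2)c(OC)c1OC
F3 | step 6 | 1,2-bis[5-(benzyloxy)-3,4-dimethoxy-2-(methoxymethoxy)phenyl]-3-(dimethylamino)prop-2-en-1-one (double-bond geometry not fixed) | COCOc1c(C(=CN(C)C)C(=O)c2cc(OCc3ccccc3)c(OC)c(OC)c2OCOC)cc(OCc2ccccc2)c(OC)c1OC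
F4 | step 6 | 6-(benzyloxy)-3-[5-(benzyloxy)-2-hydroxy-3,4-dimethoxyphenyl]-7,8-dimethoxy-4H-chromen-4-one | O=c1c(-c2cc(OCc3ccccc3)c(OC)c(OC)c2O)coc2c(OC)c(OC)c(OCc3ccccc3)cc12
F5 | step 6 | (3S,4S)-6-(benzyloxy)-3-[5-(benzyloxy)-2-hydroxy-3,4-dimethoxyphenyl]-7,8-dimethoxy-3,4-dihydro-2H-chromen-4-ol | COc1c(OC)c(OCc2ccccc2)cc(c1O)[C@H]1COc2c(OC)c(OC)c(OCc3ccccc3)cc2[C@H]1O
F6 | step 5 | 1-(benzyloxy)-5-ethenyl-2,3-dimethoxy-4-(methoxymethoxy)benzene | COCOc1c(C=C)cc(OCc2ccccc2)c(OC)c1OC
F7 | step 2 | 4,5-dimethoxy-3,6-dioxocyclohexa-1,4-diene-1-carbaldehyde | COC1=C(OC)C(=O)C(C=O)=CC1=O
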